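## Analysis of the target

The target **31** is a trans-fused hydroazulene of the daucane type in which a cyclopentane (C1–C5) shares the C1–C5 bond with a cycloheptene (C1, C5–C10). It carries the C15 methyl on the quaternary ring-fusion carbon C1, an isopropyl carbinol at C4, a 4-hydroxybenzoate on C6 and a conjugated aldehyde (C14) on C8 of the C8=C9 alkene. The four stereocentres C1, C4, C5 and C6 (1R,4R,5S,6S) lie on one edge of the bicycle, and with the C15 methyl taken as β, H5 is α (trans fusion), the C4 hydroxyl is β, the isopropyl group is α and the C6 acyloxy group is α, so H5 and H6 are trans. Sensitive functions are the enal, the tertiary alcohol, the base-labile aryl ester with its free phenol and, on the way, any β-oxygenated C4 ketone, which can eliminate or epimerise at C5. The difficulties are closing a seven-membered ring next to a quaternary carbon, setting C4–C6 relative to C1, and reaching the aldehyde level at C14 by hydride chemistry that the benzoate would not survive. The plan rests on C5, which lies between C4 (carbonyl level), C1 and C6 and can therefore be, in a precursor, a fully substituted carbinol carbon that bears a vinyl group (C6=C7) and the oxygen of a lactone running C5–O–C14(=O)–C8=C9–C10–C1. After enolisation the array C8=C14–O–C5–C6=C7 is an allyl vinyl ether, so a [3,3] shift can exchange the O–C14 link between C5 and C8 for the C6–C7 link, which makes C7–C8 and the C5=C6 alkene and leaves C14 as the carboxyl on C8. The C5=C6 alkene is then the handle for placing H5 and the C6 oxygen together, anti to C15.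

## Retrosynthetic reasoning

**C6–O acyl bond (31 ⇒ 30 ⇒ 26 + 29).** The aryl ester is cut last because it cannot coexist with the hydride reduction that adjusts C14. In diol-enal **26** only the secondary C6 hydroxyl should acylate, the tertiary C4 hydroxyl being inert. The phenol is carried as a silyl ether in acid **29**, made in one step from **27**, and is freed in the final step.

**C14 oxidation level (26 ⇒ 25 ⇒ 24 ⇒ 23).** The enal is traced to the methyl ester of **23** through the allylic alcohol **24**. Reduction and allylic oxidation are done while C6 is a silyl ether, so the three oxygens stay distinguishable and no selective acylation among free hydroxyls is needed.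

**C4–isopropyl bond (23 ⇒ 22).** The tertiary carbinol is cut to the trans-fused C4 ketone **22**, with the isopropyl group to be delivered as a carbon nucleophile. The forward addition has to come from the α-face; the C15 methyl, 1,3 to C4 on the cyclopentane, shields the β-face. The ketone has to react in preference to the conjugated ester.

**C5–H and C6–O bonds (22 ⇒ 21 ⇒ 20 ⇒ 18).** The ketone is unmasked from the ketal **21**. The C6 oxygen and H5 are removed together to give the C5=C6 alkene of **18**. One syn addition across that alkene from the face opposite C15 sets both centres and the trans fusion, so neither has to be controlled on its own. The ketal is kept through this step so that the alkene is isolated and not part of an enone.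

**Alkene position and ester (18 ⇒ 17 ⇒ 16).** The C8=C9 ester is the conjugated isomer of the C9=C10 ester **17**, the methyl ester of acid **16**. Base moves the alkene into conjugation and removes the temporary C8 centre. C7 is not acidified by the ester, so C5=C6 stays in place.

**C7–C8 bond (16 ⇒ 12), the key disconnection.** Acid **16** is a γ,δ-unsaturated acid (C5=C6–C7–C8–CO2H), the retron of an Ireland–Claisen rearrangement. Reconnecting C5 to the carboxyl oxygen and cutting C7–C8 gives the cis-fused vinyl lactone **12**. The ring stays seven-membered: O and C14 leave it, C6 and C7 enter it. The second alkene of **16** (C9=C10) shows that the enol component should be the dienol ether of an α,β-unsaturated lactone, which ring-closing metathesis delivers directly.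

**Vinyl group and lactone alkene (12 ⇒ 11 ⇒ 10 ⇒ 9).** The vinyl group is carried as a silyl-capped alkyne until the lactone alkene C8=C9 has been made by metathesis of the acrylate with the C1 allyl group in **9**. A free vinyl group would close a cyclopentene with the allyl group instead, and a free alkyne would enter enyne metathesis.

**C5–C6 and C5–O–C14 bonds (9 ⇒ 5 + 6 + 7).** The tertiary propargylic acrylate comes from ketone **5**, the acetylide of **6** and acid chloride **7**. Ketone **5** cannot enolise. Attack anti to the allyl group puts the C5 oxygen cis to C10, as the lactone requires; this centre is later erased, so its only task is to permit ring closure and the boat transition state.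

**C1–C10 bond (5 ⇒ 4 ⇒ 3 ⇒ 1 + 2).** The quaternary centre is cut to the allyl enol carbonate **4** by a decarboxylative asymmetric allylation. Compound **4** is the C4-ketalised enol carbonate **3**, obtained from the enol form of dione **1** and chloroformate **2**. The ketal blocks the second α-position and stays as the C4 mask until step 13.

## Alternatives that were turned down

**Alternative 1:** Disconnection of C5–C6 within the seven-membered ring. In the forward sense the alkenyl triflate aldehyde A1 (cyclopentenyl triflate at C5, chain C1–C10–C9=C8(CO2Me)–C7–C6HO) would be treated with CrCl2 and catalytic Ni(II). The alkenylchromium adds to the aldehyde in a Nozaki–Hiyama–Kishi closure and gives the bicyclic allylic alcohol A2. In its favour, the ring closure delivers the C6 oxygen directly, the C8=C9 ester is already in place so no conjugation step is needed, and the C4=C5 alkene of A2 is a handle for C4. Against it for this target: the C6 configuration would arise in a medium-ring closure guided only by the remote C1 centre across an sp2 C5. A1 is a β,γ-unsaturated aldehyde whose C7 methylene lies between the formyl group and the enoate and should enolise and isomerise readily. The trisubstituted enoate, with C7 and C10 cis across C8=C9, has to be built with defined geometry in a linear sequence. After closure, H5 must still be set trans to C15 and C4 taken through extra redox steps. On directness of the C6 oxygen and on having C8=C9 in place this alternative is stronger. The chosen route offers instead a robust ring-closure precursor and sets C5 and C6 together by one stereospecific syn addition governed by C15.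

**Alternative 2:** Simultaneous disconnection of C1–C5 and C7–C8. In the forward sense the acyclic dienyl vinyl diazoketone A3 would be decomposed by a chiral Rh(II) catalyst. The C5 carbenoid cyclopropanates the tethered C1=C10 alkene, and Cope rearrangement of the adduct gives the bicyclic dienone A4 with both rings and the quaternary centre formed in one operation. In its favour is unmatched skeletal step economy, and the alkene positions (C5=C6, C9=C10) are the same as after the chosen key step. Against it: vinyl diazoketones are less well behaved than vinyldiazoacetates, since they can electrocyclise to pyrazoles and give less selective carbenoids. Enantioselective intramolecular cyclopropanation of a trisubstituted alkene that creates a quaternary centre is not a secure prediction. In A4 the C4 ketone is already conjugated to C5=C6, so the C6 oxygen and H5 would have to be introduced on an enone whose C7 protons are readily removed. C14 still needs oxidation and the C9=C10 alkene still has to move. This alternative is clearly stronger in step count to the bicyclic skeleton. The chosen route offers a quaternary centre made by a reaction with close analogy and a masked C4 that keeps C5=C6 an isolated alkene.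

**Alternative 3:** Disconnection of C1–C15 and C5–C6. In the forward sense a chiral copper catalyst would add a methylaluminium reagent to 3-allylcyclopent-2-enone A5, and the aluminium enolate would be trapped by aldehyde A6 to give the anti-aldol cyclopentanone A7 with C1, C5 and C6 set. Metathesis between the allyl group and the 1,1-disubstituted alkene would then close the ring with C8=C9 in place and C14 at the alcohol level. In its favour it is the shortest and most convergent plan: three stereocentres in one step, no protecting group on C4 and no ester reduction. Against it: conjugate methylation of 3-substituted cyclopentenones is usually less selective than that of six-membered enones. The aldol fixes C5 relative to C1 by discrimination between methyl and allyl on the neighbouring quaternary carbon, and here that centre is permanent. A6 is a β,γ-unsaturated aldehyde prone to isomerisation under Lewis-acidic aluminium species. A7 is a β-hydroxy ketone with an epimerisable C5 that would face the basic isopropyl addition unprotected. On brevity this alternative is stronger. The chosen route meets the same methyl/allyl facial problem only at a centre that the key step erases, and it makes the C5/C6 pair by one syn addition.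

Key step: step 8

Remark on the chemistry: commercial **1** exists as its enol (2-hydroxy-3-methylcyclopent-2-enone) and is drawn as the dione; the ligand hand that gives (R)-**5** is assumed to be (R) by analogy with 2-methylcycloalkanone enol carbonates and is to be confirmed on **5**.
Naming: bicyclic compounds are named with the skeleton numbering of the analysis (C14 = carbon on C8, C15 = methyl on C1, α = face opposite C15).

## Route

Step 1
Reactants: 1 3-methylcyclopentane-1,2-dione; 2 allyl chloroformate
Product: 3 allyl 2-methyl-5-oxocyclopent-1-en-1-yl carbonate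
Conditions: Et3N, DMAP (cat.), CH2Cl2, 0 °C
Reagents that add atoms: allyl chloroformate (2), C=CCOC(Cl)=O
Why: O-acylation of the acidic enol of the 1,2-dione; the methyl-substituted enol is the stable tautomer, so the carbonate sits on the C5 oxygen with the C1=C5 double bond and C4 remains the only ketone.

Step 2
Reactants: 3 allyl 2-methyl-5-oxocyclopent-1-en-1-yl carbonate
Product: 4 allyl 7-methyl-1,4-dioxaspiro[4.4]non-6-en-6-yl carbonate
Conditions: TMSOCH2CH2OTMS, TMSOTf (cat.), CH2Cl2, −78 → −20 °C; pyridine quench
Reagents that add atoms: 1,2-bis(trimethylsilyloxy)ethane, C[Si](C)(C)OCCO[Si](C)(C)C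
Why: Aprotic silyl-transfer ketalisation (Noyori conditions) converts the single ketone (C4) into the dioxolane without moving the double bond or cleaving the enol carbonate; formation of the disiloxane drives it.

Step 3
Reactants: 4 allyl 7-methyl-1,4-dioxaspiro[4.4]non-6-en-6-yl carbonate
Product: 5 (R)-7-allyl-7-methyl-1,4-dioxaspiro[4.4]nonan-6-one
Conditions: Pd2(dba)3 (2.5 mol %), (R)-(p-CF3)3-t-BuPHOX (6 mol %), toluene, 25 °C
Reagents that add atoms: none
Why: Decarboxylative asymmetric allylic alkylation (Tsuji–Trost type): Pd(0) ionises the allyl carbonate, CO2 is lost and the Pd-bound tetrasubstituted enolate is allylated at C1. The chiral PHOX ligand selects the enolate face and sets the C1 quaternary centre; the C4 ketal rules out any other enolate.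

Step 4
Reactants: 5 (R)-7-allyl-7-methyl-1,4-dioxaspiro[4.4]nonan-6-one; 6 ethynyltrimethylsilane; 7 acryloyl chloride
Product: 9 (6R,7R)-7-allyl-7-methyl-6-[(trimethylsilyl)ethynyl]-1,4-dioxaspiro[4.4]nonan-6-yl acrylate, via lithium tertiary alkoxide 8 (not isolated)
Conditions: 6, n-BuLi, THF, −78 °C; then 5, −78 → 0 °C; then 7, −78 °C → rt
Reagents that add atoms: ethynyltrimethylsilane (6), C#C[Si](C)(C)C; acryloyl chloride (7), C=CC(Cl)=O
Why: 1,2-Addition of a lithium acetylide to a non-enolisable ketone, then O-acylation of the tertiary alkoxide in the same flask. The small nucleophile should approach C5 anti to the larger allyl group (syn to methyl), which places the C5 oxygen cis to C10 as the lactone needs.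

Step 5
Reactants: 9 (6R,7R)-7-allyl-7-methyl-6-[(trimethylsilyl)ethynyl]-1,4-dioxaspiro[4.4]nonan-6-yl acrylate
Product: 10 cis-fused unsaturated lactone (1R,5R) with ring C5–O–C14(=O)–C8=C9–C10–C1 and C4 ethylene ketal and C5 (trimethylsilyl)ethynyl cis to C15
Conditions: Grubbs second-generation catalyst (5 mol %), CH2Cl2 (5 mM), 40 °C
Reagents that add atoms: none
Why: Ring-closing metathesis of the allyl group with the acrylate gives the seven-membered lactone with the in-ring cis enoate. The silyl cap on the fully substituted propargylic carbon keeps the alkyne out of enyne metathesis, and only the diastereomer with O and C10 cis can close.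

Step 6
Reactants: 10 cis-fused C5-(trimethylsilyl)ethynyl lactone (1R,5R)
Product: 11 cis-fused C5-ethynyl unsaturated lactone (1R,5R)
Conditions: TBAF, AcOH, THF, 0 °C
Reagents that add atoms: none
Why: Fluoride protodesilylation of the alkynylsilane; acetic acid buffers the medium so the unsaturated lactone is not opened or attacked at C9.

Step 7
Reactants: 11 cis-fused C5-ethynyl unsaturated lactone (1R,5R)
Product: 12 cis-fused C5-vinyl unsaturated lactone (1R,5S) with C4 ethylene ketal and vinyl cis to C15
Conditions: H2 (1 atm), Lindlar catalyst, quinoline, EtOAc, rt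
Reagents that add atoms: none
Why: Lindlar semihydrogenation of a terminal alkyne stops at the alkene; the poisoned catalyst should leave the conjugated ring alkene and the tertiary allylic ester alone.

Step 8
Reactants: 12 cis-fused C5-vinyl unsaturated lactone (1R,5S)
Product: 16 (1R,8R)-4,4-ethylenedioxy-1-methylhydroazulene-5,9-diene-8-carboxylic acid (C5=C6 and C9=C10), via lithium dienolate 13 (not isolated), via trimethylsilyl dienol ether 14 (not isolated), via trimethylsilyl ester 15 (not isolated)
Conditions: LDA, THF/HMPA, −78 °C; TMSCl/Et3N, −78 °C → rt; toluene, 100 °C; then H2O/THF, rt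
Reagents that add atoms: none
Why: Proposed new method: LDA in THF/HMPA removes a γ-proton at C10 of the unsaturated lactone and O-silylation gives the 2-silyloxy-dihydrooxepine 14, whose C8=C14–O–C5–C6=C7 array is an allyl vinyl ether; on heating, a [3,3] shift forms C7–C8 and breaks C5–O. The closest known reactions are the Ireland–Claisen rearrangement of lactone silyl ketene acetals bearing a vinyl group on the carbinol carbon and the deconjugative Ireland–Claisen of acyclic allyl enoates through silyl dienol ethers; their combination within an unsaturated lactone has not been shown. The carbocyclic seven-membered ring is closed by transannular C7–C8 bonding across the lactone through a boat transition state shaped like bicyclo[3.2.2]nonane; O and C14 leave the ring as the carboxyl while C6 and C7 enter it, so the ring stays seven-membered. The one new stereocentre, C8, is fixed by suprafacial bonding on the lactone face that carries the vinyl group, that is by C1 through the cis fusion, and it is deliberately transient because step 10 removes it. The step needs bonding at the α-carbon C8 and not at the γ-carbon C10, which the six-atom array enforces because C10 cannot reach C7 in an allowed shift. It also needs the vinyl group axial over the ring, which the cis fusion and the fully substituted C5 provide. The tertiary allylic C–O bond should lower the barrier, and water cleaves the silyl ester on work-up; the acid is used at once because the C4 ketal is now allylic.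

Step 9
Reactants: 16 (1R,8R)-4,4-ethylenedioxy-1-methylhydroazulene-5,9-diene-8-carboxylic acid
Product: 17 methyl (1R,8R)-4,4-ethylenedioxy-1-methylhydroazulene-5,9-diene-8-carboxylate
Conditions: TMSCHN2, MeOH/toluene, 0 °C
Reagents that add atoms: (trimethylsilyl)diazomethane, C[Si](C)(C)C=[N+]=[N-]
Why: Neutral methylation of the carboxylic acid by the diazoalkane in methanol; the acid-labile allylic ketal and both alkenes are untouched.

Step 10
Reactants: 17 methyl (1R,8R)-4,4-ethylenedioxy-1-methylhydroazulene-5,9-diene-8-carboxylate
Product: 18 methyl (1R)-4,4-ethylenedioxy-1-methylhydroazulene-5,8-diene-8-carboxylate (C5=C6 and C8=C9)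
Conditions: NaOMe (0.2 equiv), MeOH, 0 °C → rt
Reagents that add atoms: none
Why: Base-catalysed isomerisation of the β,γ-unsaturated ester through its dienolate to the conjugated, thermodynamically preferred C8=C9 ester, which erases the C8 centre. C5=C6 cannot migrate because C7 is not acidified by the ester.

Step 11
Reactants: 18 methyl (1R)-4,4-ethylenedioxy-1-methylhydroazulene-5,8-diene-8-carboxylate
Product: 20 methyl (1R,5S,6S)-4,4-ethylenedioxy-6α-hydroxy-1-methyl-5α-H-hydroazul-8-ene-8-carboxylate (trans-fused), via C6 alkylborane 19 (not isolated)
Conditions: BH3·THF (1.1 equiv), THF, 0 °C → rt; then 30% H2O2, aq. NaOAc, 0 °C → rt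
Reagents that add atoms: hydrogen peroxide, OO
Why: Hydroboration–oxidation: borane should add to the electron-rich trisubstituted C5=C6 alkene much faster than to the conjugated ester, with boron on the less substituted C6. Syn addition from the α-face, opposite the pseudoaxial C15 methyl on the neighbouring quaternary carbon, sets 5α-H (trans fusion) and the 6α-oxygen together, and the oxidation retains configuration.

Step 12
Reactants: 20 methyl (1R,5S,6S)-4,4-ethylenedioxy-6α-hydroxy-1-methyl-5α-H-hydroazul-8-ene-8-carboxylate
Product: 21 methyl (1R,5S,6S)-6α-(tert-butyldimethylsilyloxy)-4,4-ethylenedioxy-1-methyl-5α-H-hydroazul-8-ene-8-carboxylate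
Conditions: TBSOTf, 2,6-lutidine, CH2Cl2, −78 → 0 °C
Reagents that add atoms: tert-butyldimethylsilyl triflate, CC(C)(C)[Si](C)(C)OS(=O)(=O)C(F)(F)F
Why: Silylation of a hindered secondary alcohol with a silyl triflate and a hindered base; it prevents a free β-hydroxy ketone in steps 13–14 and keeps the C6 oxygen distinct from C14 later.

Step 13
Reactants: 21 methyl (1R,5S,6S)-6α-(tert-butyldimethylsilyloxy)-4,4-ethylenedioxy-1-methyl-5α-H-hydroazul-8-ene-8-carboxylate
Product: 22 methyl (1R,5S,6S)-6α-(tert-butyldimethylsilyloxy)-1-methyl-4-oxo-5α-H-hydroazul-8-ene-8-carboxylate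
Conditions: TsOH·H2O (cat.), acetone/H2O, rt
Reagents that add atoms: water, O
Why: Acid-catalysed hydrolysis of the now non-allylic dioxolane; the hindered secondary silyl ether should survive, and mild conditions are chosen so the C5–H of the trans-fused ketone does not equilibrate.

Step 14
Reactants: 22 methyl (1R,5S,6S)-6α-(tert-butyldimethylsilyloxy)-1-methyl-4-oxo-5α-H-hydroazul-8-ene-8-carboxylate
Product: 23 methyl (1R,4R,5S,6S)-6α-(tert-butyldimethylsilyloxy)-4β-hydroxy-4α-isopropyl-1-methyl-5α-H-hydroazul-8-ene-8-carboxylate
Conditions: i-PrMgCl, CeCl3 (anhydrous), THF, −78 °C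
Reagents that add atoms: isopropylmagnesium chloride, CC(C)[Mg]Cl
Why: Organocerium addition to a hindered, enolisable ketone suppresses reduction and enolisation and should be selective for the ketone over the conjugated ester at −78 °C. Attack from the α-face, away from the C15 methyl that covers the β-face of the cyclopentanone, sets C4 with the hydroxyl β and the isopropyl group α.

Step 15
Reactants: 23 methyl (1R,4R,5S,6S)-6α-(tert-butyldimethylsilyloxy)-4β-hydroxy-4α-isopropyl-1-methyl-5α-H-hydroazul-8-ene-8-carboxylate
Product: 24 (1R,4R,5S,6S)-6α-(tert-butyldimethylsilyloxy)-8-(hydroxymethyl)-4α-isopropyl-1-methyl-5α-H-hydroazul-8-en-4β-ol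
Conditions: DIBAL-H (4 equiv), CH2Cl2, −78 → −20 °C; Rochelle salt
Reagents that add atoms: none
Why: 1,2-Reduction of the α,β-unsaturated ester to the allylic alcohol; one equivalent is consumed by the tertiary alkoxide and the silyl ether is inert.

Step 16
Reactants: 24 (1R,4R,5S,6S)-6α-(tert-butyldimethylsilyloxy)-8-(hydroxymethyl)-4α-isopropyl-1-methyl-5α-H-hydroazul-8-en-4β-ol
Product: 25 (1R,4R,5S,6S)-6α-(tert-butyldimethylsilyloxy)-4β-hydroxy-4α-isopropyl-1-methyl-5α-H-hydroazul-8-ene-8-carbaldehyde
Conditions: MnO2 (activated, excess), CH2Cl2, rt
Reagents that add atoms: none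
Why: Activated manganese dioxide oxidises only the allylic primary alcohol and stops at the enal; the tertiary alcohol cannot react.

Step 17
Reactants: 25 (1R,4R,5S,6S)-6α-(tert-butyldimethylsilyloxy)-4β-hydroxy-4α-isopropyl-1-methyl-5α-H-hydroazul-8-ene-8-carbaldehyde
Product: 26 (1R,4R,5S,6S)-4β,6α-dihydroxy-4α-isopropyl-1-methyl-5α-H-hydroazul-8-ene-8-carbaldehyde
Conditions: HF·pyridine, pyridine, THF, 0 °C → rt
Reagents that add atoms: none
Why: Fluoride cleavage of the secondary silyl ether under buffered, weakly acidic conditions that the enal and the tertiary alcohol tolerate and that do not promote oxa-Michael closure onto C9.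

Step 18
Reactants: 27 4-hydroxybenzoic acid
Product: 29 4-(tert-butyldimethylsilyloxy)benzoic acid, via bis-silylated acid 28 (not isolated)
Conditions: TBSCl (2.5 equiv), imidazole, DMF, rt; then AcOH/THF/H2O, rt
Reagents that add atoms: tert-butyldimethylsilyl chloride, CC(C)(C)[Si](C)(C)Cl
Why: Exhaustive silylation followed by selective hydrolysis of the far more labile silyl ester leaves the phenol protected and the acid free.

Step 19
Reactants: 26 (1R,4R,5S,6S)-4β,6α-dihydroxy-4α-isopropyl-1-methyl-5α-H-hydroazul-8-ene-8-carbaldehyde; 29 4-(tert-butyldimethylsilyloxy)benzoic acid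
Product: 30 (1R,4R,5S,6S)-8-formyl-4β-hydroxy-4α-isopropyl-1-methyl-5α-H-hydroazul-8-en-6α-yl 4-(tert-butyldimethylsilyloxy)benzoate
Conditions: DCC, DMAP, CH2Cl2, 0 °C → rt
Reagents that add atoms: 4-(tert-butyldimethylsilyloxy)benzoic acid (29), CC(C)(C)[Si](C)(C)Oc1ccc(C(O)=O)cc1
Why: Steglich esterification; only the secondary C6 hydroxyl should be acylated, the tertiary C4 hydroxyl being too hindered, and the protected phenol cannot compete.

Step 20
Reactants: 30 (1R,4R,5S,6S)-8-formyl-4β-hydroxy-4α-isopropyl-1-methyl-5α-H-hydroazul-8-en-6α-yl 4-(tert-butyldimethylsilyloxy)benzoate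
Product: 31 (1R,4R,5S,6S)-8-formyl-4β-hydroxy-4α-isopropyl-1-methyl-5α-H-hydroazul-8-en-6α-yl 4-hydroxybenzoate (CNP0267880.1)
Conditions: TBAF, AcOH, THF, 0 °C
Reagents that add atoms: none
Why: The silyl ether of an electron-poor phenol is cleaved quickly by buffered fluoride at 0 °C, conditions under which the benzoate, the enal and the tertiary alcohol should persist.

## Compound list

1 | 3-methylcyclopentane-1,2-dione | CC1CCC(=O)C1=O | starting material
2 | allyl chloroformate | C=CCOC(Cl)=O | starting material
3 | allyl 2-methyl-5-oxocyclopent-1-en-1-yl carbonate | C=CCOC(=O)OC1=C(C)CCC1=O | intermediate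
4 | allyl 7-methyl-1,4-dioxaspiro[4.4]non-6-en-6-yl carbonate | C=CCOC(=O)OC1=C(C)CCC12OCCO2 | intermediate
5 | (R)-7-allyl-7-methyl-1,4-dioxaspiro[4.4]nonan-6-one | C=CC[C@@]1(C)CCC2(OCCO2)C1=O | intermediate
6 | ethynyltrimethylsilane | C#C[Si](C)(C)C | starting material
7 | acryloyl chloride | C=CC(Cl)=O | starting material
8 | lithium (6R,7R)-7-allyl-7-methyl-6-[(trimethylsilyl)ethynyl]-1,4-dioxaspiro[4.4]nonan-6-olate (not isolated) | C[Si](C)(C)C#C[C@]1(O[Li])[C@@](C)(CC=C)CCC12OCCO2 | intermediate
9 | (6R,7R)-7-allyl-7-methyl-6-[(trimethylsilyl)ethynyl]-1,4-dioxaspiro[4.4]nonan-6-yl acrylate | C[Si](C)(C)C#C[C@]1(OC(=O)C=C)[C@@](C)(CC=C)CCC12OCCO2 | intermediate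
10 | cis-fused C5-(trimethylsilyl)ethynyl unsaturated lactone (1R,5R), C4 ethylene ketal | C[Si](C)(C)C#C[C@]12OC(=O)C=CC[C@@]1(C)CCC23OCCO3 | intermediate
11 | cis-fused C5-ethynyl unsaturated lactone (1R,5R), C4 ethylene ketal | C#C[C@]12OC(=O)C=CC[C@@]1(C)CCC23OCCO3 | intermediate
12 | cis-fused C5-vinyl unsaturated lactone (1R,5S), C4 ethylene ketal (key-step precursor) | C=C[C@]12OC(=O)C=CC[C@@]1(C)CCC23OCCO3 | intermediate
13 | lithium dienolate of 12 (not isolated) | C=C[C@]12OC(O[Li])=CC=C[C@@]1(C)CCC23OCCO3 | intermediate
14 | trimethylsilyl dienol ether of 12 (not isolated) | C=C[C@]12OC(O[Si](C)(C)C)=CC=C[C@@]1(C)CCC23OCCO3 | intermediate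
15 | trimethylsilyl ester of 16 (not isolated) | C[Si](C)(C)OC(=O)[C@H]1C=C[C@@]2(C)CCC3(OCCO3)C2=CC1 | intermediate
16 | (1R,8R)-4,4-ethylenedioxy-1-methylhydroazulene-5,9-diene-8-carboxylic acid (key-step product) | OC(=O)[C@H]1C=C[C@@]2(C)CCC3(OCCO3)C2=CC1 | intermediate
17 | methyl (1R,8R)-4,4-ethylenedioxy-1-methylhydroazulene-5,9-diene-8-carboxylate | COC(=O)[C@H]1C=C[C@@]2(C)CCC3(OCCO3)C2=CC1 | intermediate
18 | methyl (1R)-4,4-ethylenedioxy-1-methylhydroazulene-5,8-diene-8-carboxylate | COC(=O)C1=CC[C@@]2(C)CCC3(OCCO3)C2=CC1 | intermediate
19 | C6α-boryl adduct of 18, 5α-H (not isolated) | COC(=O)C1=CC[C@@]2(C)CCC3(OCCO3)[C@@H]2[C@@H](B)C1 | intermediate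
20 | methyl (1R,5S,6S)-4,4-ethylenedioxy-6α-hydroxy-1-methyl-5α-H-hydroazul-8-ene-8-carboxylate | COC(=O)C1=CC[C@@]2(C)CCC3(OCCO3)[C@@H]2[C@@H](O)C1 | intermediate
21 | 6α-tert-butyldimethylsilyl ether of 20 | COC(=O)C1=CC[C@@]2(C)CCC3(OCCO3)[C@@H]2[C@@H](O[Si](C)(C)C(C)(C)C)C1 | intermediate
22 | methyl (1R,5S,6S)-6α-(tert-butyldimethylsilyloxy)-1-methyl-4-oxo-5α-H-hydroazul-8-ene-8-carboxylate | COC(=O)C1=CC[C@@]2(C)CCC(=O)[C@@H]2[C@@H](O[Si](C)(C)C(C)(C)C)C1 | intermediate
23 | methyl (1R,4R,5S,6S)-6α-(tert-butyldimethylsilyloxy)-4β-hydroxy-4α-isopropyl-1-methyl-5α-H-hydroazul-8-ene-8-carboxylate | COC(=O)C1=CC[C@@]2(C)CC[C@@](O)(C(C)C)[C@@H]2[C@@H](O[Si](C)(C)C(C)(C)C)C1 | intermediate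
24 | (1R,4R,5S,6S)-6α-(tert-butyldimethylsilyloxy)-8-(hydroxymethyl)-4α-isopropyl-1-methyl-5α-H-hydroazul-8-en-4β-ol | OCC1=CC[C@@]2(C)CC[C@@](O)(C(C)C)[C@@H]2[C@@H](O[Si](C)(C)C(C)(C)C)C1 | intermediate
25 | (1R,4R,5S,6S)-6α-(tert-butyldimethylsilyloxy)-4β-hydroxy-4α-isopropyl-1-methyl-5α-H-hydroazul-8-ene-8-carbaldehyde | O=CC1=CC[C@@]2(C)CC[C@@](O)(C(C)C)[C@@H]2[C@@H](O[Si](C)(C)C(C)(C)C)C1 | intermediate
26 | (1R,4R,5S,6S)-4β,6α-dihydroxy-4α-isopropyl-1-methyl-5α-H-hydroazul-8-ene-8-carbaldehyde | O=CC1=CC[C@@]2(C)CC[C@@](O)(C(C)C)[C@@H]2[C@@H](O)C1 | intermediate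
27 | 4-hydroxybenzoic acid | OC(=O)c1ccc(O)cc1 | starting material
28 | tert-butyldimethylsilyl 4-(tert-butyldimethylsilyloxy)benzoate (not isolated) | CC(C)(C)[Si](C)(C)OC(=O)c1ccc(O[Si](C)(C)C(C)(C)C)cc1 | intermediate
29 | 4-(tert-butyldimethylsilyloxy)benzoic acid | CC(C)(C)[Si](C)(C)Oc1ccc(C(O)=O)cc1 | intermediate
30 | (1R,4R,5S,6S)-8-formyl-4β-hydroxy-4α-isopropyl-1-methyl-5α-H-hydroazul-8-en-6α-yl 4-(tert-butyldimethylsilyloxy)benzoate | O=CC1=CC[C@@]2(C)CC[C@@](O)(C(C)C)[C@@H]2[C@@H](OC(=O)c3ccc(O[Si](C)(C)C(C)(C)C)cc3)C1 | intermediate
31 | (1R,4R,5S,6S)-8-formyl-4β-hydroxy-4α-isopropyl-1-methyl-5α-H-hydroazul-8-en-6α-yl 4-hydroxybenzoate (CNP0267880.1) | CC(C)[C@]1(O)CC[C@]2(C)CC=C(C=O)C[C@H](OC(=O)c3ccc(O)cc3)[C@H]21 | target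

## Step count and least certain steps

Total: 20 steps. Longest linear sequence: 19 steps (steps 1–17, 19 and 20); step 18 is a one-step side branch.

**Step 8 (key step, labelled as a proposed new method).** The most likely failure is at enolisation: the amide may add to C9 instead of removing the C10 proton, although the in-ring cis enoate geometry favours γ-deprotonation, or the dienolate may silylate on carbon. If the silyl dienol ether does form, it may decompose on heating before the strained boat transition state is reached. Fallback with known chemistry, setting out from **12**: copper-catalysed conjugate borylation (B2pin2, CuCl/DPEphos, NaOt-Bu, MeOH, THF) should give the saturated C9-pinacolboryl lactone F1 and, after sodium perborate oxidation in the same flask, the C9-hydroxy lactone F2 as the isolated product. Silylation (TBSOTf, 2,6-lutidine) converts F2 into the C9-silyloxy lactone F3 with C8 as its only acidic site. F3 is a simple lactone with a vinyl group on the carbinol carbon: its trimethylsilyl ketene acetal F4 (LDA in the presence of TMSCl/Et3N, THF, −78 °C) should undergo the established ring-contracting Ireland–Claisen rearrangement in toluene at 100 °C to the trimethylsilyl ester F5 of the carbocyclic acid, and water then cleaves this to the C9-silyloxy acid F6 on work-up. Methylation (TMSCHN2) gives the methyl ester F7 of this acid. Base-induced E1cB loss of the silanolate from F7 (t-BuOK, THF, 0 °C) can place the alkene only at C8=C9 and returns to the route at **18**.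

**Step 11.** The risks are competing reduction of the conjugated ester by borane and incomplete facial control at the hindered C5=C6 alkene. Fallback, setting out from **18**: epoxidation with mCPBA (NaHCO3, CH2Cl2, 0 °C), which should touch only the electron-rich alkene and approach from the face opposite C15, gives the 5α,6α-epoxide F8 with the C6 oxygen already in place. Reductive opening of F8 with titanocene(III) (Cp2TiCl2, Mn, 1,4-cyclohexadiene, THF, rt) breaks the C5–O bond homolytically, and hydrogen-atom transfer to the tertiary C5 radical, expected from the face opposite C15, gives the 6α-alcohol and returns to the route at **20**.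

**Step 4.** The risk is poor facial discrimination between methyl and allyl at the hindered C5 ketone, which would waste material as the diastereomer that cannot lactonise. Fallback, setting out from **5**: the acetylide addition is run without the acylation and quenched with NH4Cl, and the two carbinols are separated. The desired (6R,7R)-carbinol F9 is acylated on its own through alkoxide **8** (LiHMDS, then **7**) and returns to the route at **9**. The C5-epimeric carbinol F10 is fragmented by base-catalysed retro-alkynylation (t-BuOK cat., toluene, reflux) to **5** and **6**, which are recycled.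

**Step 3.** The risk is insufficient enantiomeric excess, because five-membered-ring enolates are usually discriminated less well than six-membered ones. Fallback, setting out from **16** and coming back at **16**: the scalemic acid is enriched by crystallisation with 1-phenylethylamine (used as whichever enantiomer forms the less soluble salt with the (1R,8R)-acid), which gives the 1-phenylethylammonium carboxylate salt F11 in enriched form. Brief treatment of F11 with cold aqueous citric acid releases enriched **16**.

**Step 14.** The risks are β-hydride reduction or enolisation of the hindered ketone (with loss of the C6 silyloxy group or C5 epimerisation), competing attack on the ester, and erosion of α-facial selectivity by the C6 substituent. Fallback, setting out from **22**: isopropenylmagnesium bromide/CeCl3, a smaller sp2 nucleophile that cannot act as a hydride donor, should give the 4α-isopropenyl carbinol F12 in place of the isopropyl carbinol. Chemoselective hydrogenation of the 1,1-disubstituted alkene of F12 with Wilkinson's catalyst (H2, benzene) leaves the trisubstituted enoate and returns to the route at **23**.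

**Step 2.** The risk is sluggish ketalisation of the deactivated enone carbonyl, or loss of the enol carbonate under the silyl triflate. Fallback, setting out from **1**: acid-catalysed mono-ketalisation of the dione (ethylene glycol, TsOH, benzene, Dean–Stark) gives the racemic ketal ketone 7-methyl-1,4-dioxaspiro[4.4]nonan-6-one F13 , whose only enolisable position is C1. Its lithium enolate F14 (LiHMDS, THF, −78 °C) is O-acylated with **2** and returns to the route at **4**; in this order the regiochemistry of the ketalisation is the open point.

## Further compounds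

F1 | step 8 | saturated C9-(pinacolboryl) cis-fused C5-vinyl lactone (1R,5S; C9 unassigned) | C=C[C@]12OC(=O)CC(B4OC(C)(C)C(C)(C)O4)C[C@@]1(C)CCC23OCCO3
F2 | step 8 | saturated C9-hydroxy cis-fused C5-vinyl lactone (1R,5S; C9 unassigned) | C=C[C@]12OC(=O)CC(O)C[C@@]1(C)CCC23OCCO3
F3 | step 8 | C9-(tert-butyldimethylsilyloxy) cis-fused C5-vinyl lactone | C=C[C@]12OC(=O)CC(O[Si](C)(C)C(C)(C)C)C[C@@]1(C)CCC23OCCO3
F4 | step 8 | trimethylsilyl ketene acetal of F3 | C=C[C@]12OC(O[Si](C)(C)C)=CC(O[Si](C)(C)C(C)(C)C)C[C@@]1(C)CCC23OCCO3
F5 | step 8 | trimethylsilyl ester of F6 | C[Si](C)(C)OC(=O)[C@H]1C(O[Si](C)(C)C(C)(C)C)C[C@@]2(C)CCC3(OCCO3)C2=CC1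
F6 | step 8 | (1R,8R)-9-(tert-butyldimethylsilyloxy)-4,4-ethylenedioxy-1-methylhydroazul-5-ene-8-carboxylic acid | OC(=O)[C@H]1C(O[Si](C)(C)C(C)(C)C)C[C@@]2(C)CCC3(OCCO3)C2=CC1
F7 | step 8 | methyl ester of F6 | COC(=O)[C@H]1C(O[Si](C)(C)C(C)(C)C)C[C@@]2(C)CCC3(OCCO3)C2=CC1
F8 | step 11 | methyl (1R)-5α,6α-epoxy-4,4-ethylenedioxy-1-methylhydroazul-8-ene-8-carboxylate | COC(=O)C1=CC[C@@]2(C)CCC3(OCCO3)[C@]2(O4)[C@@H]4C1
F9 | step 4 | (6R,7R)-7-allyl-7-methyl-6-[(trimethylsilyl)ethynyl]-1,4-dioxaspiro[4.4]nonan-6-ol | C[Si](C)(C)C#C[C@]1(O)[C@@](C)(CC=C)CCC12OCCO2
F10 | step 4 | (6S,7R)-7-allyl-7-methyl-6-[(trimethylsilyl)ethynyl]-1,4-dioxaspiro[4.4]nonan-6-ol (C5 epimer) | C[Si](C)(C)C#C[C@@]1(O)[C@@](C)(CC=C)CCC12OCCO2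
F11 | step 3 | 1-phenylethylammonium salt of 16 (hand of the amine not drawn) | CC([NH3+])c1ccccc1.[O-]C(=O)[C@H]1C=C[C@@]2(C)CCC3(OCCO3)C2=CC1
F12 | step 14 | methyl (1R,5S,6S)-6α-(tert-butyldimethylsilyloxy)-4β-hydroxy-4α-isopropenyl-1-methyl-5α-H-hydroazul-8-ene-8-carboxylate | COC(=O)C1=CC[C@@]2(C)CC[C@@](O)(C(C)=C)[C@@H]2[C@@H](O[Si](C)(C)C(C)(C)C)C1
F13 | step 2 | 7-methyl-1,4-dioxaspiro[4.4]nonan-6-one (racemic) | CC1CCC2(OCCO2)C1=O
F14 | step 2 | lithium enolate of F13 | [Li]OC1=C(C)CCC12OCCO2
A1 | alternative 1 | alkenyl triflate aldehyde (C5 triflate, C6 aldehyde, C8=C9 ester) | COC(=O)/C(CC=O)=C/C[C@@]1(C)CCC=C1OS(=O)(=O)C(F)(F)F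
A2 | alternative 1 | bicyclic allylic alcohol (C6–OH, C4=C5, C8=C9 ester) | COC(=O)C1=CC[C@@]2(C)CCC=C2[C@@H](O)C1
A3 | alternative 2 | acyclic dienyl vinyl diazoketone | C=CC(=[N+]=[N-])C(=O)CC/C(C)=C/C=C/CO[Si](C)(C)C(C)(C)C
A4 | alternative 2 | bicyclic dienone (C4 ketone, C5=C6, C9=C10, C8 silyloxymethyl) | O=C1CC[C@]2(C)C=C[C@H](CO[Si](C)(C)C(C)(C)C)CC=C12
A5 | alternative 3 | 3-allylcyclopent-2-enone | C=CCC1=CC(=O)CC1
A6 | alternative 3 | 3-[(tert-butyldimethylsilyloxy)methyl]but-3-enal | C=C(CC=O)CO[Si](C)(C)C(C)(C)C
A7 | alternative 3 | anti-aldol cyclopentanone with C1, C5 and C6 set | O=C1CC[C@](C)(CC=C)[C@H]1[C@@H](O)CC(=C)CO[Si](C)(C)C(C)(C)C
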